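Retrosynthesis: ring A is opened at C4a–C8a and C7–C8 with CO2 put back across C4a and C7, which leaves a 2-pyranone and a boryl ynoate joined by the C1–O2 ester; then the alkynyl C–B bond, the ester C–O bond, C3–C4 (aldol) and C4'–C5' (epoxide opening) are cut.
Enabling feature: in ring A the oxygen on C6 is meta to the alkyl-bearing C4a, which is the pattern of a 4-alkoxy-6-alkyl-2-pyranone, and the atoms C4, C3, O2 and C1 of ring B form a four-atom ester link from that pyranone to a propiolate.
Forward: the chain is joined by epoxide opening, cut back to an aldehyde and attached to the pyranone methyl by aldol addition; oxidation, enzymatic reduction, propiolate ester formation and alkyne borylation follow; rings B and A then form together in one thermal cascade; C–B oxidation and hydrogenolysis finish.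
Stereochemistry: C6' is carried unchanged from (S)-1,2-epoxyheptane; C3 is set by ketoreductase reduction of the C3 ketone; the key step leaves no new stereocentre.
Protection: the C6 phenol and the C6' alcohol are both benzyl ethers, so one hydrogenolysis frees them; boron on C8 stands for the third hydroxyl.
Key step: step 10

Remark: locants C1–C8a refer to the isochromanone core and C1'–C11' to the side chain; the enzyme of step 7 is assumed to be an (R)-selective, NADPH-dependent ketoreductase picked from a commercial panel.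

Step 1
Reactants: 1 (S)-1,2-epoxyheptane; 2 6-bromohex-1-ene
Product: 4 (8S)-tridec-1-en-8-ol, via hex-5-enylmagnesium bromide 3 (not isolated)
Conditions: 2, Mg, THF, rt; then 1, CuI (10 mol %), THF, −30 to 0 °C
Reagents that add atoms: none
Why: Copper-catalysed opening of a terminal epoxide by a primary Grignard reagent (SN2 at the unsubstituted carbon) joins C4' to C5'; the carbinol carbon is not attacked, so the S configuration of 1 becomes that of C6'.

Step 2
Reactants: 4 (8S)-tridec-1-en-8-ol
Product: 5 (8S)-8-(benzyloxy)tridec-1-ene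
Conditions: NaH, BnBr, n-Bu4NI (cat.), THF/DMF, 0 °C to rt
Reagents that add atoms: benzyl bromide, BrCc1ccccc1
Why: Williamson ether synthesis on the secondary alkoxide; the terminal alkene is inert, and benzyl is chosen so that the last step removes it together with the aryl benzyl ether.

Step 3
Reactants: 5 (8S)-8-(benzyloxy)tridec-1-ene
Product: 7 (7S)-7-(benzyloxy)dodecanal, via secondary ozonide 6 (not isolated)
Conditions: O3, CH2Cl2, −78 °C (to first blue colour); then PPh3, −78 °C to rt
Reagents that add atoms: ozone, [O-][O+]=O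
Why: Ozonolysis of a monosubstituted alkene with reductive work-up gives the aldehyde one carbon shorter; stopping at the end point should spare the benzyl ether, and the stereocentre is remote.

Step 4
Reactants: 8 4-hydroxy-6-methyl-2H-pyran-2-one
Product: 9 4-(benzyloxy)-6-methyl-2H-pyran-2-one
Conditions: BnBr, K2CO3, DMF, rt
Reagents that add atoms: benzyl bromide, BrCc1ccccc1
Why: O-Alkylation of a vinylogous carboxylic acid (Williamson type); with carbonate in a dipolar aprotic solvent the anion should react mainly at the 4-oxygen, giving the 4-alkoxy-2-pyranone needed as diene.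

Step 5
Reactants: 9 4-(benzyloxy)-6-methyl-2H-pyran-2-one; 7 (7S)-7-(benzyloxy)dodecanal
Product: 11 4-(benzyloxy)-6-[(2RS,8S)-8-(benzyloxy)-2-hydroxytridecyl]-2H-pyran-2-one, via lithiated pyranone 10 (not isolated)
Conditions: 9, LiN(i-Pr)2, THF, −78 °C; then 7, −78 °C
Reagents that add atoms: none
Why: Vinylogous aldol addition: the amide base removes a proton from the 6-methyl group and the extended enolate adds through its exocyclic carbon to the aldehyde, forming C3–C4; the new carbinol needs no control because step 6 removes it.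

Step 6
Reactants: 11 4-(benzyloxy)-6-[(2RS,8S)-8-(benzyloxy)-2-hydroxytridecyl]-2H-pyran-2-one
Product: 12 4-(benzyloxy)-6-[(8S)-8-(benzyloxy)-2-oxotridecyl]-2H-pyran-2-one
Conditions: Dess–Martin periodinane, NaHCO3, CH2Cl2, 0 °C to rt
Reagents that add atoms: none
Why: Dess–Martin oxidation of a secondary alcohol under buffered, non-basic conditions, which should avoid dehydration of the β-hydroxyalkyl pyranone to the conjugated alkene.

Step 7
Reactants: 12 4-(benzyloxy)-6-[(8S)-8-(benzyloxy)-2-oxotridecyl]-2H-pyran-2-one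
Product: 13 4-(benzyloxy)-6-[(2R,8S)-8-(benzyloxy)-2-hydroxytridecyl]-2H-pyran-2-one
Conditions: (R)-selective ketoreductase, NADP+ (cat.), i-PrOH, KH2PO4/K2HPO4 buffer (pH 7), DMSO (10 vol %), 30 °C
Reagents that add atoms: none
Why: Enzymatic carbonyl reduction (hydride transfer from NADPH, recycled by i-PrOH); because the carbonyl lies between two methylene groups of similar size, the enzyme pocket and not a steric bias of a small-molecule hydride reagent is relied on to fix the face, which sets the future C3 as R while the remote S centre is untouched.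

Step 8
Reactants: 13 4-(benzyloxy)-6-[(2R,8S)-8-(benzyloxy)-2-hydroxytridecyl]-2H-pyran-2-one; 14 propiolic acid
Product: 15 (2R,8S)-8-(benzyloxy)-1-[4-(benzyloxy)-2-oxo-2H-pyran-6-yl]tridecan-2-yl prop-2-ynoate
Conditions: DCC, DMAP (5 mol %), CH2Cl2, −20 to 0 °C
Reagents that add atoms: none
Why: Steglich esterification, the usual route to propiolates of secondary alcohols; low temperature limits addition of DMAP to the ynoate, and the carbinol C–O bond is not broken, so R is retained.

Step 9
Reactants: 15 (2R,8S)-8-(benzyloxy)-1-[4-(benzyloxy)-2-oxo-2H-pyran-6-yl]tridecan-2-yl prop-2-ynoate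
Product: 18 (2R,8S)-8-(benzyloxy)-1-[4-(benzyloxy)-2-oxo-2H-pyran-6-yl]tridecan-2-yl 3-(4,4,5,5-tetramethyl-1,3,2-dioxaborolan-2-yl)prop-2-ynoate, via lithium acetylide 16 (not isolated), via lithium alkynylborate 17 (not isolated)
Conditions: LiN(SiMe3)2 (1.0 equiv), THF, −78 °C; i-PrOBpin, −78 °C; HCl (Et2O), −78 °C to rt; used crude
Reagents that add atoms: 2-isopropoxy-4,4,5,5-tetramethyl-1,3,2-dioxaborolane, CC(C)OB1OC(C)(C)C(C)(C)O1
Why: Standard alkynylboronate synthesis (deprotonation of the terminal alkyne, capture of the acetylide by a borate ester, release of the boronic ester with anhydrous acid); the alkyne C–H is the most acidic site, and one equivalent of the weaker amide base at −78 °C should leave the pyranone-activated methylene alone.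

Step 10
Reactants: 18 (2R,8S)-8-(benzyloxy)-1-[4-(benzyloxy)-2-oxo-2H-pyran-6-yl]tridecan-2-yl 3-(4,4,5,5-tetramethyl-1,3,2-dioxaborolan-2-yl)prop-2-ynoate
Product: 20 (3R)-6-(benzyloxy)-3-[(6S)-6-(benzyloxy)undecyl]-8-(4,4,5,5-tetramethyl-1,3,2-dioxaborolan-2-yl)-3,4-dihydro-1H-isochromen-1-one, via bridged cycloadduct 19 (not isolated)
Conditions: o-dichlorobenzene (0.01 M, dry, degassed), 180 °C, sealed tube
Reagents that add atoms: none
Why: Proposed new method: on heating, the 4-alkoxypyranone (diene termini C3 and C6) should add across the tethered boryl ynoate in an intramolecular Diels–Alder reaction to give the CO2-bridged adduct 19, which loses CO2 by retro-[4+2] and aromatises; the closest known reaction types are the intermolecular cycloaddition of 2-pyranones with alkynylboronic esters (arylboronic esters after CO2 loss) and the intramolecular pyranone–alkyne benzannulation, whereas an ester tether carrying a boryl ynoate has not been shown. Ring B closes as a six-membered lactone through the new C4a–C8a bond, with C4, C3, O2 and C1 as the tether between pyranone C6 and the α-carbon of the ynoate, and ring A is completed by the C7–C8 bond and becomes benzene when the bridge leaves. No stereocentre survives the cascade, since both bridgeheads of 19 end as aromatic carbons and C3 and C6' take no part. The pairing is electronically matched (normal electron demand), the nucleophilic pyranone C3 meeting the boron-bearing β-carbon of the electron-poor ynoate. The step needs regioselectivity, which the four-atom tether secures because only the fused six-membered lactone orientation is attainable and it puts boron on C8, and chemoselectivity against β-elimination of the ester and against protodeboronation, for which high dilution, a neutral aprotic solvent and exclusion of water are chosen.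

Step 11
Reactants: 20 (3R)-6-(benzyloxy)-3-[(6S)-6-(benzyloxy)undecyl]-8-(4,4,5,5-tetramethyl-1,3,2-dioxaborolan-2-yl)-3,4-dihydro-1H-isochromen-1-one
Product: 21 (3R)-6-(benzyloxy)-3-[(6S)-6-(benzyloxy)undecyl]-8-hydroxy-3,4-dihydro-1H-isochromen-1-one
Conditions: NaBO3·4H2O, THF/H2O, rt
Reagents that add atoms: sodium perborate tetrahydrate (drawn without water of crystallisation), [Na+].[Na+].O[B-]1(O)OO[B-](O)(O)OO1
Why: Oxidation of an arylboronic ester to the phenol by perborate (1,2-shift of aryl from boron to oxygen); the mild medium should leave the lactone and both benzyl ethers intact.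

Step 12
Reactants: 21 (3R)-6-(benzyloxy)-3-[(6S)-6-(benzyloxy)undecyl]-8-hydroxy-3,4-dihydro-1H-isochromen-1-one
Product: 22 (3R)-6,8-dihydroxy-3-[(6S)-6-hydroxyundecyl]-3,4-dihydro-1H-isochromen-1-one
Conditions: H2 (1 atm), Pd/C, EtOAc/EtOH, rt
Reagents that add atoms: none
Why: Hydrogenolysis of benzyl ethers over Pd/C should cleave the aryl and the secondary alkyl benzyl ether in one operation; the lactone C3–O bond is not benzylic and neither stereocentre is touched.

Compound list
1 | (S)-1,2-epoxyheptane | CCCCC[C@H]1CO1 | starting material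
2 | 6-bromohex-1-ene | C=CCCCCBr | starting material
3 | hex-5-enylmagnesium bromide | C=CCCCC[Mg]Br | intermediate (not isolated)
4 | (8S)-tridec-1-en-8-ol | CCCCC[C@H](O)CCCCCC=C | intermediate
5 | (8S)-8-(benzyloxy)tridec-1-ene | CCCCC[C@H](OCc1ccccc1)CCCCCC=C | intermediate
6 | 3-[(6S)-6-(benzyloxy)undecyl]-1,2,4-trioxolane (secondary ozonide, ring carbon unspecified) | CCCCC[C@H](OCc1ccccc1)CCCCCC1OCOO1 | intermediate (not isolated)
7 | (7S)-7-(benzyloxy)dodecanal | CCCCC[C@H](OCc1ccccc1)CCCCCC=O | intermediate
8 | 4-hydroxy-6-methyl-2H-pyran-2-one | Cc1cc(O)cc(=O)o1 | starting material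
9 | 4-(benzyloxy)-6-methyl-2H-pyran-2-one | Cc1cc(OCc2ccccc2)cc(=O)o1 | intermediate
10 | 4-(benzyloxy)-6-(lithiomethyl)-2H-pyran-2-one (extended enolate) | [Li]Cc1cc(OCc2ccccc2)cc(=O)o1 | intermediate (not isolated)
11 | 4-(benzyloxy)-6-[(2RS,8S)-8-(benzyloxy)-2-hydroxytridecyl]-2H-pyran-2-one | CCCCC[C@H](OCc1ccccc1)CCCCCC(O)Cc1cc(OCc2ccccc2)cc(=O)o1 | intermediate
12 | 4-(benzyloxy)-6-[(8S)-8-(benzyloxy)-2-oxotridecyl]-2H-pyran-2-one | CCCCC[C@H](OCc1ccccc1)CCCCCC(=O)Cc1cc(OCc2ccccc2)cc(=O)o1 | intermediate
13 | 4-(benzyloxy)-6-[(2R,8S)-8-(benzyloxy)-2-hydroxytridecyl]-2H-pyran-2-one | CCCCC[C@H](OCc1ccccc1)CCCCC[C@@H](O)Cc1cc(OCc2ccccc2)cc(=O)o1 | intermediate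
14 | propiolic acid | C#CC(=O)O | starting material
15 | (2R,8S)-8-(benzyloxy)-1-[4-(benzyloxy)-2-oxo-2H-pyran-6-yl]tridecan-2-yl prop-2-ynoate | CCCCC[C@H](OCc1ccccc1)CCCCC[C@@H](OC(=O)C#C)Cc1cc(OCc2ccccc2)cc(=O)o1 | intermediate
16 | lithium acetylide of 15 | CCCCC[C@H](OCc1ccccc1)CCCCC[C@@H](OC(=O)C#C[Li])Cc1cc(OCc2ccccc2)cc(=O)o1 | intermediate (not isolated)
17 | lithium isopropoxy(alkynyl)pinacolborate derived from 16 | CCCCC[C@H](OCc1ccccc1)CCCCC[C@@H](OC(=O)C#C[B-]1(OC(C)C)OC(C)(C)C(C)(C)O1)Cc1cc(OCc2ccccc2)cc(=O)o1.[Li+] | intermediate (not isolated)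
18 | (2R,8S)-8-(benzyloxy)-1-[4-(benzyloxy)-2-oxo-2H-pyran-6-yl]tridecan-2-yl 3-(4,4,5,5-tetramethyl-1,3,2-dioxaborolan-2-yl)prop-2-ynoate | CCCCC[C@H](OCc1ccccc1)CCCCC[C@@H](OC(=O)C#CB1OC(C)(C)C(C)(C)O1)Cc1cc(OCc2ccccc2)cc(=O)o1 | intermediate (key-step precursor)
19 | bridged cycloadduct of 18: 2-oxabicyclo[2.2.2]octa-5,7-dien-3-one fused to the six-membered lactone, bridgehead configuration unspecified | CCCCC[C@H](OCc1ccccc1)CCCCC[C@@H]1CC23OC(=O)C(C(OCc4ccccc4)=C2)C(B2OC(C)(C)C(C)(C)O2)=C3C(=O)O1 | intermediate (not isolated)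
20 | (3R)-6-(benzyloxy)-3-[(6S)-6-(benzyloxy)undecyl]-8-(4,4,5,5-tetramethyl-1,3,2-dioxaborolan-2-yl)-3,4-dihydro-1H-isochromen-1-one | CCCCC[C@H](OCc1ccccc1)CCCCC[C@@H]1Cc2cc(OCc3ccccc3)cc(B3OC(C)(C)C(C)(C)O3)c2C(=O)O1 | intermediate (key-step product)
21 | (3R)-6-(benzyloxy)-3-[(6S)-6-(benzyloxy)undecyl]-8-hydroxy-3,4-dihydro-1H-isochromen-1-one | CCCCC[C@H](OCc1ccccc1)CCCCC[C@@H]1Cc2cc(OCc3ccccc3)cc(O)c2C(=O)O1 | intermediate
22 | (3R)-6,8-dihydroxy-3-[(6S)-6-hydroxyundecyl]-3,4-dihydro-1H-isochromen-1-one | CCCCC[C@H](O)CCCCC[C@@H]1Cc2cc(O)cc(O)c2C(=O)O1 | target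

Total steps: 12. Longest linear sequence: 11 steps (steps 1–3 and 5–12 from 1 and 2); step 4 prepares the second fragment from 8.

Steps most likely to fail

1. Step 10 (proposed new method). Thermal β-elimination of the ester from the pyranone-activated C4 methylene, or a cycloaddition held back because the ester prefers the s-trans conformation, may consume 18 before rings A and B form. The fallback sets out from 13 and returns at 20. It uses the known intermolecular cycloaddition of 2-pyranones with alkynylboronic esters, with electronic instead of tether control of regiochemistry. Alcohol 13 would be silylated (Et3SiCl, imidazole, CH2Cl2) to the triethylsilyl ether F1. F1 would be heated in mesitylene at about 170 °C with ethyl 3-(pinacolboryl)prop-2-ynoate F2, itself prepared from ethyl propiolate by the lithiation–borylation of step 9. After loss of CO2 this should give the arylboronate benzoate F3, with the ester carbon next to the side chain because the nucleophilic pyranone C3 bonds to the boron-bearing alkyne carbon. Camphorsulfonic acid in wet THF, then warm toluene, would remove the silyl group and close the lactone to 20.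

2. Step 9. Deprotonation at the pyranone-activated methylene instead of the alkyne C–H would start loss of the ester by elimination, and the alkynyl C–B bond may be cleaved by moisture during isolation. The fallback sets out from 13 and 14 and returns at 20. It places the masked phenol on the alkyne without strong base and brings boron in after the arene is made. Propiolic acid 14 would be converted (NBS, AgNO3 cat., acetone) to 3-bromopropiolic acid F4. Steglich esterification of 13 with F4 would give the bromopropiolate F5. The thermal cascade of step 10 should then deliver the 8-bromo lactone F6. Miyaura borylation (B2pin2, PdCl2(dppf), KOAc, dioxane, 80 °C) would return 20.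

3. Step 7. Facial discrimination may be insufficient, or turnover low, for a very lipophilic ketone whose carbonyl sits between two methylene groups. The fallback sets out from 7 and returns at 13. It sets the carbinol on a β-keto ester, where asymmetric hydrogenation is reliable, and builds the pyranone afterwards.
   - Roskamp homologation of 7 (ethyl diazoacetate, SnCl2, CH2Cl2) would give the β-keto ester F7.
   - Noyori hydrogenation (H2, RuCl2[(R)-BINAP], EtOH) would give the β-hydroxy ester F8, the 3R configuration following the established sense of this catalyst.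
   - Silylation (TBSCl, imidazole) would give the silyl ether F9.
   - Claisen acylation of the dianion of methyl acetoacetate (NaH, then n-BuLi, THF, −78 to 0 °C) by F9 would give the 3,5-dioxo ester F10.
   - Ring closure with DBU in warm toluene would give the 4-hydroxypyranone F11.
   - O-Benzylation (BnBr, K2CO3, DMF) would give the benzyl ether F12.
   - Cleavage of the silyl ether with aqueous HF in acetonitrile would return 13.

Further compounds
F1 | step 10 | 4-(benzyloxy)-6-[(2R,8S)-8-(benzyloxy)-2-(triethylsilyloxy)tridecyl]-2H-pyran-2-one | CCCCC[C@H](OCc1ccccc1)CCCCC[C@@H](O[Si](CC)(CC)CC)Cc1cc(OCc2ccccc2)cc(=O)o1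
F2 | step 10 | ethyl 3-(4,4,5,5-tetramethyl-1,3,2-dioxaborolan-2-yl)prop-2-ynoate | CCOC(=O)C#CB1OC(C)(C)C(C)(C)O1
F3 | step 10 | ethyl 4-(benzyloxy)-2-[(2R,8S)-8-(benzyloxy)-2-(triethylsilyloxy)tridecyl]-6-(4,4,5,5-tetramethyl-1,3,2-dioxaborolan-2-yl)benzoate | CCCCC[C@H](OCc1ccccc1)CCCCC[C@@H](O[Si](CC)(CC)CC)Cc1cc(OCc2ccccc2)cc(B2OC(C)(C)C(C)(C)O2)c1C(=O)OCC
F4 | step 9 | 3-bromoprop-2-ynoic acid | OC(=O)C#CBr
F5 | step 9 | (2R,8S)-8-(benzyloxy)-1-[4-(benzyloxy)-2-oxo-2H-pyran-6-yl]tridecan-2-yl 3-bromoprop-2-ynoate | CCCCC[C@H](OCc1ccccc1)CCCCC[C@@H](OC(=O)C#CBr)Cc1cc(OCc2ccccc2)cc(=O)o1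
F6 | step 9 | (3R)-6-(benzyloxy)-3-[(6S)-6-(benzyloxy)undecyl]-8-bromo-3,4-dihydro-1H-isochromen-1-one | CCCCC[C@H](OCc1ccccc1)CCCCC[C@@H]1Cc2cc(OCc3ccccc3)cc(Br)c2C(=O)O1
F7 | step 7 | ethyl (9S)-9-(benzyloxy)-3-oxotetradecanoate | CCCCC[C@H](OCc1ccccc1)CCCCCC(=O)CC(=O)OCC
F8 | step 7 | ethyl (3R,9S)-9-(benzyloxy)-3-hydroxytetradecanoate | CCCCC[C@H](OCc1ccccc1)CCCCC[C@@H](O)CC(=O)OCC
F9 | step 7 | ethyl (3R,9S)-9-(benzyloxy)-3-(tert-butyldimethylsilyloxy)tetradecanoate | CCCCC[C@H](OCc1ccccc1)CCCCC[C@@H](O[Si](C)(C)C(C)(C)C)CC(=O)OCC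
F10 | step 7 | methyl (7R,13S)-13-(benzyloxy)-7-(tert-butyldimethylsilyloxy)-3,5-dioxooctadecanoate | CCCCC[C@H](OCc1ccccc1)CCCCC[C@@H](O[Si](C)(C)C(C)(C)C)CC(=O)CC(=O)CC(=O)OC
F11 | step 7 | 6-[(2R,8S)-8-(benzyloxy)-2-(tert-butyldimethylsilyloxy)tridecyl]-4-hydroxy-2H-pyran-2-one | CCCCC[C@H](OCc1ccccc1)CCCCC[C@@H](O[Si](C)(C)C(C)(C)C)Cc1cc(O)cc(=O)o1
F12 | step 7 | 4-(benzyloxy)-6-[(2R,8S)-8-(benzyloxy)-2-(tert-butyldimethylsilyloxy)tridecyl]-2H-pyran-2-one | CCCCC[C@H](OCc1ccccc1)CCCCC[C@@H](O[Si](C)(C)C(C)(C)C)Cc1cc(OCc2ccccc2)cc(=O)o1
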